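The route rests on the C6–C7 bond, the edge shared by the ten-membered carbocycle (ring A, C1–C10) and the butenolide (ring B, O–C12–C11=C7–C6). C7 is the β-carbon of the C12 enoate and C6 a carbinol carbon beside the C4–C5 epoxide. One intramolecular Nozaki–Hiyama–Kishi coupling of a (Z)-β-iodoenoate with an α,β-epoxy aldehyde therefore closes ring A, sets C6 and lets the new alkoxide lactonise onto the cis methyl ester to close ring B, which gives the target directly. The precursor is an open-chain, fully acylated C6 aldehyde that carries the epoxide, the C1 ketone and the C7 iodide.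

Key step: step 16

Remark (numbering): C1 ketone carbon, C2, C3, C4/C5 epoxide carbons, C6 lactone carbinol carbon, C7=C11 butenolide alkene, C8 propanoyloxy carbon, C9, C10 acetoxy carbon, C12 lactone carbonyl, C13 acetoxymethyl carbon, C14 methyl on C10, C15 methyl on C4.

Remark (assumption): (R,R)-ProPhenol is taken as the ligand enantiomer that gives the 8S carbinol in step 9; if the sense is the opposite, the (S,S) ligand is used.

Step 1
Reactants: 1 3-methylbut-2-en-1-ol (prenol); 2 4-methoxybenzyl chloride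
Product: 3 4-methoxybenzyl prenyl ether
Conditions: NaH, Bu4NI (cat.), THF, 0 °C to rt
Reagents that add atoms: none
Why: Williamson ether synthesis of the primary allylic alkoxide with the benzylic chloride; no stereocentre is involved.

Step 2
Reactants: 3 4-methoxybenzyl prenyl ether
Product: 4 (E)-4-[(4-methoxybenzyl)oxy]-2-methylbut-2-en-1-ol
Conditions: SeO2 (cat.), t-BuOOH, salicylic acid (cat.), CH2Cl2, rt
Reagents that add atoms: selenium dioxide, O=[Se]=O (catalytic oxygen carrier); tert-butyl hydroperoxide, CC(C)(C)OO (terminal oxidant)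
Why: Selenium dioxide allylic oxidation (ene reaction then [2,3]-shift) attacks the (E)-methyl group of the trisubstituted alkene and should give the E allylic alcohol.

Step 3
Reactants: 4 (E)-4-[(4-methoxybenzyl)oxy]-2-methylbut-2-en-1-ol
Product: 5 (E)-1-bromo-4-[(4-methoxybenzyl)oxy]-2-methylbut-2-ene
Conditions: CBr4, PPh3, CH2Cl2, 0 °C
Reagents that add atoms: tetrabromomethane, BrC(Br)(Br)Br
Why: Appel bromination of the primary allylic alcohol should proceed by SN2 displacement without allylic shift, so the E geometry is kept.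

Step 4
Reactants: 6 (2S,5S)-2-tert-butyl-5-methyl-1,3-dioxolan-4-one; 7 tert-butyl(2-iodoethoxy)dimethylsilane
Product: 8 (2S,5R)-2-tert-butyl-5-[2-(tert-butyldimethylsilyloxy)ethyl]-5-methyl-1,3-dioxolan-4-one
Conditions: LiN(i-Pr)2, THF, −78 °C; then 7, DMPU, −78 to −30 °C
Reagents that add atoms: none
Why: Seebach alkylation (self-regeneration of stereocentres): the lithium enolate is alkylated on the face anti to the tert-butyl group, which sets C10 with overall retention.

Step 5
Reactants: 8 (2S,5R)-2-tert-butyl-5-[2-(tert-butyldimethylsilyloxy)ethyl]-5-methyl-1,3-dioxolan-4-one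
Product: 9 (R)-5-(tert-butyldimethylsilyloxy)-3-hydroxy-3-methylpentan-2-one
Conditions: MeLi, THF, −78 °C; aq. NH4Cl
Reagents that add atoms: methyllithium, [Li]C
Why: Acyl substitution at the dioxolanone carbonyl: the lithium hemiketal should be stable at low temperature and collapse on work-up to the methyl ketone with loss of pivalaldehyde, so no second addition occurs and C10 is untouched.

Step 6
Reactants: 9 (R)-5-(tert-butyldimethylsilyloxy)-3-hydroxy-3-methylpentan-2-one; 5 (E)-1-bromo-4-[(4-methoxybenzyl)oxy]-2-methylbut-2-ene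
Product: 10 (3R,7E)-1-(tert-butyldimethylsilyloxy)-3-hydroxy-9-[(4-methoxybenzyl)oxy]-3,7-dimethylnon-7-en-4-one
Conditions: LiN(i-Pr)2 (2.2 equiv), THF, −78 °C; then 5, −78 to −20 °C
Reagents that add atoms: none
Why: Enolate alkylation: C10 is quaternary, so the alkoxide–enolate dianion can only form at the C2 methyl group and should displace the allylic bromide by SN2 to form C2–C3.

Step 7
Reactants: 10 (3R,7E)-1-(tert-butyldimethylsilyloxy)-3-hydroxy-9-[(4-methoxybenzyl)oxy]-3,7-dimethylnon-7-en-4-one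
Product: 11 (3R,7E)-1,3-dihydroxy-9-[(4-methoxybenzyl)oxy]-3,7-dimethylnon-7-en-4-one
Conditions: Bu4NF, THF, 0 °C
Reagents that add atoms: none
Why: Fluoride-mediated cleavage of the primary silyl ether; the 4-methoxybenzyl ether and the alkene are inert.

Step 8
Reactants: 11 (3R,7E)-1,3-dihydroxy-9-[(4-methoxybenzyl)oxy]-3,7-dimethylnon-7-en-4-one
Product: 12 (3R,7E)-3-hydroxy-9-[(4-methoxybenzyl)oxy]-3,7-dimethyl-4-oxonon-7-enal
Conditions: Dess–Martin periodinane, NaHCO3, CH2Cl2, 0 °C; used crude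
Reagents that add atoms: none
Why: Dess–Martin oxidation of the primary alcohol to the C8 aldehyde; the tertiary C10 hydroxyl cannot be oxidised.

Step 9
Reactants: 12 (3R,7E)-3-hydroxy-9-[(4-methoxybenzyl)oxy]-3,7-dimethyl-4-oxonon-7-enal; 13 methyl propiolate
Product: 14 methyl (4S,6R,10E)-4,6-dihydroxy-12-[(4-methoxybenzyl)oxy]-6,10-dimethyl-7-oxododec-10-en-2-ynoate
Conditions: Me2Zn, (R,R)-ProPhenol (20 mol %), Ph3PO, toluene, 4 °C
Reagents that add atoms: none
Why: Zinc–ProPhenol asymmetric alkynylation: the zinc alkynylide adds to the aldehyde (not the ketone) on the face chosen by the ligand, which sets C8 as S.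

Step 10
Reactants: 14 methyl (4S,6R,10E)-4,6-dihydroxy-12-[(4-methoxybenzyl)oxy]-6,10-dimethyl-7-oxododec-10-en-2-ynoate
Product: 15 methyl (4S,6R,10E)-6-hydroxy-12-[(4-methoxybenzyl)oxy]-6,10-dimethyl-7-oxo-4-(propanoyloxy)dodec-10-en-2-ynoate
Conditions: (EtCO)2O, pyridine, DMAP (cat.), CH2Cl2, −20 °C
Reagents that add atoms: propanoic anhydride, CCC(=O)OC(=O)CC
Why: DMAP-catalysed acylation should take the secondary propargylic hydroxyl and leave the tertiary C10 hydroxyl; C8 is not touched.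

Step 11
Reactants: 15 methyl (4S,6R,10E)-6-hydroxy-12-[(4-methoxybenzyl)oxy]-6,10-dimethyl-7-oxo-4-(propanoyloxy)dodec-10-en-2-ynoate
Product: 16 methyl (2Z,4S,6R,10E)-6-hydroxy-2-(hydroxymethyl)-3-iodo-12-[(4-methoxybenzyl)oxy]-6,10-dimethyl-7-oxo-4-(propanoyloxy)dodeca-2,10-dienoate
Conditions: MgI2, CH2O (monomer in THF, excess), CH2Cl2, −78 to 0 °C
Reagents that add atoms: magnesium iodide, [Mg+2].[I-].[I-]; formaldehyde, C=O
Why: MgI2-promoted iodo-aldol (β-iodo Morita–Baylis–Hillman) reaction: iodide adds to C7 and the magnesium allenolate should capture formaldehyde at C11 anti to iodine, which places iodine cis to the ester and C13 cis to C8.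

Step 12
Reactants: 16 methyl (2Z,4S,6R,10E)-6-hydroxy-2-(hydroxymethyl)-3-iodo-12-[(4-methoxybenzyl)oxy]-6,10-dimethyl-7-oxo-4-(propanoyloxy)dodeca-2,10-dienoate
Product: 17 methyl (2Z,4S,6R,10E)-6-acetoxy-2-(acetoxymethyl)-3-iodo-12-[(4-methoxybenzyl)oxy]-6,10-dimethyl-7-oxo-4-(propanoyloxy)dodeca-2,10-dienoate
Conditions: Ac2O, Et3N, DMAP, CH2Cl2, rt
Reagents that add atoms: acetic anhydride, CC(=O)OC(C)=O
Why: DMAP-catalysed acetylation of the primary C13 hydroxyl and, more slowly, of the tertiary α-ketol hydroxyl at C10.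

Step 13
Reactants: 17 methyl (2Z,4S,6R,10E)-6-acetoxy-2-(acetoxymethyl)-3-iodo-12-[(4-methoxybenzyl)oxy]-6,10-dimethyl-7-oxo-4-(propanoyloxy)dodeca-2,10-dienoate
Product: 18 methyl (2Z,4S,6R,10E)-6-acetoxy-2-(acetoxymethyl)-12-hydroxy-3-iodo-6,10-dimethyl-7-oxo-4-(propanoyloxy)dodeca-2,10-dienoate
Conditions: DDQ, CH2Cl2/pH 7 buffer, 0 °C
Reagents that add atoms: none
Why: Oxidative cleavage of the 4-methoxybenzyl ether by DDQ under neutral conditions, which the esters, the ketone and the iodoalkene tolerate.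

Step 14
Reactants: 18 methyl (2Z,4S,6R,10E)-6-acetoxy-2-(acetoxymethyl)-12-hydroxy-3-iodo-6,10-dimethyl-7-oxo-4-(propanoyloxy)dodeca-2,10-dienoate
Product: 19 methyl (2Z,4S,6R)-6-acetoxy-2-(acetoxymethyl)-9-[(2R,3R)-3-(hydroxymethyl)-2-methyloxiran-2-yl]-3-iodo-6-methyl-7-oxo-4-(propanoyloxy)non-2-enoate
Conditions: Ti(OiPr)4, D-(−)-diethyl tartrate, t-BuOOH, 4 Å molecular sieves, CH2Cl2, −20 °C
Reagents that add atoms: tert-butyl hydroperoxide, CC(C)(C)OO
Why: Sharpless asymmetric epoxidation of the E allylic alcohol: the D-(−)-tartrate complex delivers oxygen to the face that gives the 4R,5R epoxide, and the electron-poor iodoenoate is not epoxidised.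

Step 15
Reactants: 19 methyl (2Z,4S,6R)-6-acetoxy-2-(acetoxymethyl)-9-[(2R,3R)-3-(hydroxymethyl)-2-methyloxiran-2-yl]-3-iodo-6-methyl-7-oxo-4-(propanoyloxy)non-2-enoate
Product: 20 methyl (2Z,4S,6R)-6-acetoxy-2-(acetoxymethyl)-9-[(2R,3S)-3-formyl-2-methyloxiran-2-yl]-3-iodo-6-methyl-7-oxo-4-(propanoyloxy)non-2-enoate
Conditions: Dess–Martin periodinane, NaHCO3, CH2Cl2, 0 °C; used at once
Reagents that add atoms: none
Why: Buffered Dess–Martin oxidation of the epoxy alcohol to the epoxy aldehyde without epimerisation at C5 (the descriptor changes only because the priorities change).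

Step 16
Reactants: 20 methyl (2Z,4S,6R)-6-acetoxy-2-(acetoxymethyl)-9-[(2R,3S)-3-formyl-2-methyloxiran-2-yl]-3-iodo-6-methyl-7-oxo-4-(propanoyloxy)non-2-enoate
Product: 22 CNP0285168.1 (target), via ten-membered γ-hydroxy enoate 21 (not isolated)
Conditions: CrCl2 (excess), NiCl2 (cat.), DMSO, rt, slow addition of 20 at high dilution
Reagents that add atoms: none
Why: Zerovalent nickel inserts into the C7–I bond, the alkenyl group passes to trivalent chromium and adds to the C6 aldehyde, and the chromium alkoxide then attacks the cis C12 methyl ester (Nozaki–Hiyama–Kishi reaction followed by lactonisation). The closest known reaction types are the Ni/Cr coupling of (Z)-β-iodoenoates with aldehydes that gives butenolides directly and divalent-chromium closures of α,β-epoxy aldehydes to ten-membered carbocycles. Ring A closes by 10-exo-trig addition of C7 to the C6 carbonyl and ring B by 5-exo-trig acyl substitution of O6 at C12. The new C6 stereocentre is controlled by the adjacent C5 epoxide carbon and the macrocyclic geometry: C7 should attack anti to the C5–O bond with the bulky chromium-bound carbonyl oxygen on the H5 side, turned away from the C4 substituents and the ring interior (the same face as in a Cram chelate with the epoxide oxygen), which gives 6S. The step needs aldehyde-over-ketone and ring-over-oligomer selectivity and retention of the Z geometry; these rest on the low reactivity of alkenylchromium towards the neopentylic C1 ketone, on high dilution, and on the configurational stability of the alkenylchromium.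

Compound list
1 | 3-methylbut-2-en-1-ol (prenol) | CC(C)=CCO | starting material
2 | 4-methoxybenzyl chloride | COc1ccc(CCl)cc1 | starting material
3 | 4-methoxybenzyl prenyl ether | COc1ccc(COCC=C(C)C)cc1 | intermediate
4 | (E)-4-[(4-methoxybenzyl)oxy]-2-methylbut-2-en-1-ol | COc1ccc(COC/C=C(\C)CO)cc1 | intermediate
5 | (E)-1-bromo-4-[(4-methoxybenzyl)oxy]-2-methylbut-2-ene | COc1ccc(COC/C=C(\C)CBr)cc1 | intermediate
6 | (2S,5S)-2-tert-butyl-5-methyl-1,3-dioxolan-4-one | C[C@@H]1O[C@H](C(C)(C)C)OC1=O | starting material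
7 | tert-butyl(2-iodoethoxy)dimethylsilane | CC(C)(C)[Si](C)(C)OCCI | starting material
8 | (2S,5R)-2-tert-butyl-5-[2-(tert-butyldimethylsilyloxy)ethyl]-5-methyl-1,3-dioxolan-4-one | C[C@]1(CCO[Si](C)(C)C(C)(C)C)O[C@H](C(C)(C)C)OC1=O | intermediate
9 | (R)-5-(tert-butyldimethylsilyloxy)-3-hydroxy-3-methylpentan-2-one | CC(=O)[C@](C)(O)CCO[Si](C)(C)C(C)(C)C | intermediate
10 | (3R,7E)-1-(tert-butyldimethylsilyloxy)-3-hydroxy-9-[(4-methoxybenzyl)oxy]-3,7-dimethylnon-7-en-4-one | COc1ccc(COC/C=C(\C)CCC(=O)[C@](C)(O)CCO[Si](C)(C)C(C)(C)C)cc1 | intermediate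
11 | (3R,7E)-1,3-dihydroxy-9-[(4-methoxybenzyl)oxy]-3,7-dimethylnon-7-en-4-one | COc1ccc(COC/C=C(\C)CCC(=O)[C@](C)(O)CCO)cc1 | intermediate
12 | (3R,7E)-3-hydroxy-9-[(4-methoxybenzyl)oxy]-3,7-dimethyl-4-oxonon-7-enal | COc1ccc(COC/C=C(\C)CCC(=O)[C@](C)(O)CC=O)cc1 | intermediate
13 | methyl propiolate | C#CC(=O)OC | starting material
14 | methyl (4S,6R,10E)-4,6-dihydroxy-12-[(4-methoxybenzyl)oxy]-6,10-dimethyl-7-oxododec-10-en-2-ynoate | COc1ccc(COC/C=C(\C)CCC(=O)[C@](C)(O)C[C@H](O)C#CC(=O)OC)cc1 | intermediate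
15 | methyl (4S,6R,10E)-6-hydroxy-12-[(4-methoxybenzyl)oxy]-6,10-dimethyl-7-oxo-4-(propanoyloxy)dodec-10-en-2-ynoate | COc1ccc(COC/C=C(\C)CCC(=O)[C@](C)(O)C[C@H](OC(=O)CC)C#CC(=O)OC)cc1 | intermediate
16 | methyl (2Z,4S,6R,10E)-6-hydroxy-2-(hydroxymethyl)-3-iodo-12-[(4-methoxybenzyl)oxy]-6,10-dimethyl-7-oxo-4-(propanoyloxy)dodeca-2,10-dienoate | COc1ccc(COC/C=C(\C)CCC(=O)[C@](C)(O)C[C@H](OC(=O)CC)/C(I)=C(\CO)C(=O)OC)cc1 | intermediate
17 | methyl (2Z,4S,6R,10E)-6-acetoxy-2-(acetoxymethyl)-3-iodo-12-[(4-methoxybenzyl)oxy]-6,10-dimethyl-7-oxo-4-(propanoyloxy)dodeca-2,10-dienoate | COc1ccc(COC/C=C(\C)CCC(=O)[C@](C)(OC(C)=O)C[C@H](OC(=O)CC)/C(I)=C(\COC(C)=O)C(=O)OC)cc1 | intermediate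
18 | methyl (2Z,4S,6R,10E)-6-acetoxy-2-(acetoxymethyl)-12-hydroxy-3-iodo-6,10-dimethyl-7-oxo-4-(propanoyloxy)dodeca-2,10-dienoate | OC/C=C(\C)CCC(=O)[C@](C)(OC(C)=O)C[C@H](OC(=O)CC)/C(I)=C(\COC(C)=O)C(=O)OC | intermediate
19 | methyl (2Z,4S,6R)-6-acetoxy-2-(acetoxymethyl)-9-[(2R,3R)-3-(hydroxymethyl)-2-methyloxiran-2-yl]-3-iodo-6-methyl-7-oxo-4-(propanoyloxy)non-2-enoate | OC[C@H]1O[C@]1(C)CCC(=O)[C@](C)(OC(C)=O)C[C@H](OC(=O)CC)/C(I)=C(\COC(C)=O)C(=O)OC | intermediate
20 | methyl (2Z,4S,6R)-6-acetoxy-2-(acetoxymethyl)-9-[(2R,3S)-3-formyl-2-methyloxiran-2-yl]-3-iodo-6-methyl-7-oxo-4-(propanoyloxy)non-2-enoate | O=C[C@H]1O[C@]1(C)CCC(=O)[C@](C)(OC(C)=O)C[C@H](OC(=O)CC)/C(I)=C(\COC(C)=O)C(=O)OC | intermediate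
21 | ten-membered γ-hydroxy enoate (4R,5R,6S,8S,10R; C6 hydroxyl cis to the C12 methyl ester; formed as its trivalent-chromium alkoxide) | CCC(=O)O[C@H]1C[C@@](C)(OC(C)=O)C(=O)CC[C@@]2(C)O[C@@H]2[C@@H](O)/C1=C(\C(=O)OC)COC(C)=O | intermediate
22 | CNP0285168.1 (4R,5R,6S,8S,10R) | CCC(=O)O[C@H]1C[C@@](C)(OC(C)=O)C(=O)CC[C@@]2(C)O[C@@H]2[C@H]2OC(=O)C(COC(C)=O)=C12 | target

Total step count: 16. Longest linear sequence: 14 steps (steps 1–3, then steps 6–16); the branch from 6 runs 13 steps (steps 4–16).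

Steps most likely to fail

Step 16 (key step). The alkenylchromium may add to the C1 ketone through a five-membered transition state, or to a second molecule, faster than it closes the ten-membered ring; the C6 face selectivity may also be low. The fallback removes the internal competitor by a redox detour. It sets out from 19: NaBH4/CeCl3·7H2O in MeOH at −78 °C reduces the C1 ketone to the C1 carbinol (either epimer; the centre is removed later), giving epoxy diol F1. TEMPO/PhI(OAc)2 then oxidises only the primary alcohol to the hydroxy epoxy aldehyde F2. The same CrCl2/NiCl2 closure gives the 1-hydroxy γ-hydroxy enoate F3 (not isolated) and from it the 1-hydroxy lactone F4. Dess–Martin oxidation of the C1 hydroxyl returns to the route at 22.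

Step 11. The iodo-allenolate may be captured on the wrong face (E/Z mixture at C7=C11) or by the C1 ketone instead of formaldehyde. The fallback uses substrate direction and sets out from 14. The iodo-aldol is run on the free C8 carbinol as its magnesium alkoxide, which holds formaldehyde at O8 and delivers it to C11 from the C8 side; any isomer with the ester cis to C8 lactonises and is removed. This gives diol iodide F5. Acetyl chloride/2,4,6-collidine at −78 °C acetylates only the primary C13 hydroxyl to give monoacetate F6. Propanoic anhydride/DMAP gives the C8 propanoate F7, and Ac2O/DMAP acetylates the tertiary C10 hydroxyl to return at 17.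

Step 9. A zinc enolate may form at C2 and cyclise onto the C8 aldehyde, the β-hydroxyl may be eliminated, or facial control may be poor. The fallback separates C–C bond formation from stereocontrol and sets out from 12. Lithium methyl propiolate (from 13 and LiN(i-Pr)2, THF, −90 °C) adds quickly to the aldehyde to give the C8-epimeric propargylic alcohols F8. Dess–Martin oxidation gives ynone F9. Asymmetric transfer hydrogenation with RuCl(p-cymene)[(S,S)-TsDPEN] and HCO2H/Et3N reduces only the ynone and returns to the route at 14.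

Further compounds
F1 | step 16 | epoxy diol (C1 carbinol of 19, either C1 epimer) | OC[C@H]1O[C@]1(C)CCC(O)[C@](C)(OC(C)=O)C[C@H](OC(=O)CC)/C(I)=C(\COC(C)=O)C(=O)OC
F2 | step 16 | hydroxy epoxy aldehyde (C1 carbinol of 20) | O=C[C@H]1O[C@]1(C)CCC(O)[C@](C)(OC(C)=O)C[C@H](OC(=O)CC)/C(I)=C(\COC(C)=O)C(=O)OC
F3 | step 16 | ten-membered 1-hydroxy γ-hydroxy enoate (C1 carbinol of 21, not isolated) | CCC(=O)O[C@H]1C[C@@](C)(OC(C)=O)C(O)CC[C@@]2(C)O[C@@H]2[C@@H](O)/C1=C(\C(=O)OC)COC(C)=O
F4 | step 16 | 1-hydroxy lactone (C1 carbinol of 22) | CCC(=O)O[C@H]1C[C@@](C)(OC(C)=O)C(O)CC[C@@]2(C)O[C@@H]2[C@H]2OC(=O)C(COC(C)=O)=C12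
F5 | step 11 | diol iodide: methyl (2Z,4S,6R,10E)-4,6-dihydroxy-2-(hydroxymethyl)-3-iodo-12-[(4-methoxybenzyl)oxy]-6,10-dimethyl-7-oxododeca-2,10-dienoate | COc1ccc(COC/C=C(\C)CCC(=O)[C@](C)(O)C[C@H](O)/C(I)=C(\CO)C(=O)OC)cc1
F6 | step 11 | monoacetate: methyl (2Z,4S,6R,10E)-2-(acetoxymethyl)-4,6-dihydroxy-3-iodo-12-[(4-methoxybenzyl)oxy]-6,10-dimethyl-7-oxododeca-2,10-dienoate | COc1ccc(COC/C=C(\C)CCC(=O)[C@](C)(O)C[C@H](O)/C(I)=C(\COC(C)=O)C(=O)OC)cc1
F7 | step 11 | C8 propanoate: methyl (2Z,4S,6R,10E)-2-(acetoxymethyl)-6-hydroxy-3-iodo-12-[(4-methoxybenzyl)oxy]-6,10-dimethyl-7-oxo-4-(propanoyloxy)dodeca-2,10-dienoate | COc1ccc(COC/C=C(\C)CCC(=O)[C@](C)(O)C[C@H](OC(=O)CC)/C(I)=C(\COC(C)=O)C(=O)OC)cc1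
F8 | step 9 | C8-epimeric propargylic alcohols: methyl (6R,10E)-4,6-dihydroxy-12-[(4-methoxybenzyl)oxy]-6,10-dimethyl-7-oxododec-10-en-2-ynoate | COc1ccc(COC/C=C(\C)CCC(=O)[C@](C)(O)CC(O)C#CC(=O)OC)cc1
F9 | step 9 | ynone: methyl (6R,10E)-6-hydroxy-12-[(4-methoxybenzyl)oxy]-6,10-dimethyl-4,7-dioxododec-10-en-2-ynoate | COc1ccc(COC/C=C(\C)CCC(=O)[C@](C)(O)CC(=O)C#CC(=O)OC)cc1
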